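**Direct plan and its weak points**

A direct plan would O-alkylate 2,4-dibromo-6-methoxyphenol A1 with racemic 2-chlorocyclohexanone A2 (K2CO3, KI, DMF) to the α-aryloxy ketone A3. It would then turn the cyclohexanone into ring A in one pot with four equivalents of Br2 in hot AcOH, through 2-(2,4-dibromo-6-methoxyphenoxy)phenol A4.
- The brominative dehydrogenation of A3 would be weak: two α-bromination/dehydrobromination cycles must each pick the right α-carbon, polybromination and HBr cleavage of the methyl ether compete, and no intermediate can be purified.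
- The two closing ring brominations would be weak: the bromines of ring A are placed last by electrophilic substitution, stopped only by the Br2 count, so under- and over-brominated congeners would have to be separated at the end.
- The ether-forming alkylation would be weak: a di-ortho-substituted, weakly nucleophilic phenoxide must attack a secondary α-halo ketone prone to elimination and Favorskii chemistry, and ring A is bought saturated and must later lose six hydrogens.

**Retrosynthetic overview of the new route**

Ring A is a 3,5-dibromocatechol unit. Its C2(Br)–C3(H)–C4(Br)–C5(H) segment is the C3–C6 diene of 3,5-dibromo-2H-pyran-2-one, and C1(OH)/C6(OAr) are the two carbons of a ketene acetal of an aryloxyacetic acid.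
The key disconnection cuts the C1–C2 and C5–C6 bonds of ring A: a pyrone Diels–Alder reaction, loss of CO2 and loss of silanol turn the pyrone into the arene.
Ring B is bought complete and ring A is formed last, already carrying both bromines, the OH and the ether oxygen. No late bromination or dehydrogenation is needed, and the only C–O alkylation is at a primary carbon.

Key step: step 3

Assumption: 2,4-dibromo-6-methoxyphenol and 3,5-dibromo-2H-pyran-2-one are taken as purchasable catalogue compounds.

**Route**

Step 1
Reactants: 1 2,4-dibromo-6-methoxyphenol; 2 bromoacetic acid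
Product: 3 2-(2,4-dibromo-6-methoxyphenoxy)acetic acid
Conditions: 2 (1.5 equiv), NaOH (4 equiv), H2O, 100 °C; then aq HCl to pH 1, 20 °C
Reagents that add atoms: none
Why: Williamson ether synthesis in which the phenoxide of 1 displaces bromide from the primary carbon of bromoacetate (SN2), a carbon with no β-hydrogen and so no elimination pathway, and no stereocentre is formed.

Step 2
Reactants: 3 2-(2,4-dibromo-6-methoxyphenoxy)acetic acid
Product: 5 1-(2,4-dibromo-6-methoxyphenoxy)-2,2-bis(trimethylsilyloxy)ethene, via trimethylsilyl ester 4 (not isolated)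
Conditions: Me3SiCl (1.05 equiv), Et3N (1.1 equiv), THF, 0 °C; then Me3SiCl (1.3 equiv), LiN(SiMe3)2 (1.15 equiv), −78 to 0 °C; pentane, filtration under Ar, used crude
Reagents that add atoms: chlorotrimethylsilane, C[Si](C)(C)Cl
Why: Silyl ester formation followed by kinetic enolisation and O-silylation (Ainsworth-type synthesis of a bis(trimethylsilyl) ketene acetal), in which the α-aryloxy CH2 is by far the most acidic site and the silyl chloride present in the flask should trap the enolate on oxygen before the amide base can touch the ring B hydrogen between the two bromines; the two silyloxy groups are identical, so no alkene geometry has to be controlled.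

Step 3
Reactants: 5 1-(2,4-dibromo-6-methoxyphenoxy)-2,2-bis(trimethylsilyloxy)ethene; 6 3,5-dibromo-2H-pyran-2-one
Product: 10 2,4-dibromo-6-(2,4-dibromo-6-methoxyphenoxy)phenol (target), via bicyclic lactone 7 (not isolated), via cyclohexadiene 8 (not isolated), via aryl trimethylsilyl ether 9 (not isolated)
Conditions: 5 (1.5 equiv), toluene, 110 °C, sealed tube; then 1 M HCl, THF, 20 °C
Reagents that add atoms: none
Why: Inverse-electron-demand Diels–Alder reaction of the electron-poor diene C3=C4–C5=C6 of pyrone 6 with the electron-rich ketene acetal 5 should give the bridged lactone 7, which loses CO2 by retro-[4+2] to diene 8; 1,2-elimination of trimethylsilanol then aromatises 8 to silyl ether 9, and dilute acid frees the phenol 10. The closest known reaction type is the benzannulation of 2-pyrones with ketene acetals such as 1,1-dimethoxyethene and 1,1,2-trimethoxyethene (loss of CO2 and alcohol), together with the cycloaddition of 3,5-dibromo-2-pyrone with enol ethers and silyl enol ethers. Ring A is closed by an intermolecular [4+2] cycloaddition that forms its C1–C2 and C5–C6 bonds at once, and the three sp3 centres of 7 are transient and all become aromatic carbons, so no stereocentre has to be controlled. The step needs one regiochemistry: the nucleophilic aryloxy-bearing CH of 5 must bond to C6, the electrophilic terminus of the pyrone, and the bis(silyloxy) carbon to the bromine-bearing C3, which is the orientation expected for electron-rich dienophiles with 3-bromo- and 3,5-dibromo-2-pyrones and which places the OH next to C2–Br and the ether oxygen next to C5–H. Aromatisation can only expel silanol, because the acetal carbon bears no hydrogen and the only removable hydrogen sits on the aryloxy carbon, so the diaryl ether oxygen is kept and both bromines of ring A come from the pyrone.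

**Compound list**

1 | 2,4-dibromo-6-methoxyphenol | COc1cc(Br)cc(Br)c1O | starting material
2 | bromoacetic acid | OC(=O)CBr | starting material
3 | 2-(2,4-dibromo-6-methoxyphenoxy)acetic acid | COc1cc(Br)cc(Br)c1OCC(=O)O | intermediate
4 | trimethylsilyl 2-(2,4-dibromo-6-methoxyphenoxy)acetate (not isolated) | COc1cc(Br)cc(Br)c1OCC(=O)O[Si](C)(C)C | intermediate
5 | 1-(2,4-dibromo-6-methoxyphenoxy)-2,2-bis(trimethylsilyloxy)ethene | COc1cc(Br)cc(Br)c1OC=C(O[Si](C)(C)C)O[Si](C)(C)C | intermediate
6 | 3,5-dibromo-2H-pyran-2-one | O=C1OC=C(Br)C=C1Br | starting material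
7 | 4,7-dibromo-6-(2,4-dibromo-6-methoxyphenoxy)-5,5-bis(trimethylsilyloxy)-2-oxabicyclo[2.2.2]oct-7-en-3-one (racemic, endo/exo mixture at C6, not isolated) | O=C1OC2C(Br)=CC1(Br)C(O[Si](C)(C)C)(O[Si](C)(C)C)C2Oc1c(Br)cc(Br)cc1OC | intermediate
8 | 1,3-dibromo-5-(2,4-dibromo-6-methoxyphenoxy)-6,6-bis(trimethylsilyloxy)cyclohexa-1,3-diene (racemic, not isolated) | COc1cc(Br)cc(Br)c1OC1C=C(Br)C=C(Br)C1(O[Si](C)(C)C)O[Si](C)(C)C | intermediate
9 | [2,4-dibromo-6-(2,4-dibromo-6-methoxyphenoxy)phenoxy]trimethylsilane (not isolated) | COc1cc(Br)cc(Br)c1Oc1cc(Br)cc(Br)c1O[Si](C)(C)C | intermediate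
10 | 2,4-dibromo-6-(2,4-dibromo-6-methoxyphenoxy)phenol (achiral) | COc1cc(Br)cc(Br)c1Oc1cc(Br)cc(Br)c1O | target

Total step count: 3. Longest linear sequence: 3 steps (1 → 3 → 5 → 10).

**Steps most likely to fail**

1. Step 3. The ketene acetal may add stepwise (Mukaiyama–Michael attack at C6, then silyl transfer and opening of the pyrone) instead of closing the ring, the cycloaddition may take the reverse orientation, or CO2 extrusion from the bridged lactone may be incomplete. The fallback sets out from 1 and comes back at 10. Phenol 1 would be arylated by nucleophilic aromatic substitution on commercial 2,4-dibromo-6-fluorobenzaldehyde (K2CO3, DMF, 80 °C), whose ortho formyl group activates the fluoride, to give 2,4-dibromo-6-(2,4-dibromo-6-methoxyphenoxy)benzaldehyde F1. Baeyer–Villiger (Dakin-type) oxidation with mCPBA in CH2Cl2 should give 2,4-dibromo-6-(2,4-dibromo-6-methoxyphenoxy)phenyl formate F2, and aqueous NaOH in MeOH followed by HCl would release 10 with all four bromines already in place.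

2. Step 2. The amide base may metalate ring B at the hydrogen between the two bromines and cause halogen migration, silylation may go to carbon instead of oxygen, or the ketene acetal may hydrolyse on handling. The fallback sets out from 1 and comes back at 10 without any enolate. Nucleophilic aromatic substitution of 1 on 1-fluoro-2-nitrobenzene (K2CO3, DMF, 90 °C) would give 1,5-dibromo-3-methoxy-2-(2-nitrophenoxy)benzene F3. Reduction with Fe and NH4Cl in EtOH/H2O at 80 °C would give 2-(2,4-dibromo-6-methoxyphenoxy)aniline F4. Diazotisation (NaNO2, aqueous H2SO4, 0 °C) would give 2-(2,4-dibromo-6-methoxyphenoxy)benzenediazonium hydrogen sulfate F5, hydrolysed with Cu2O and Cu(NO3)2 in water at 20 °C to 2-(2,4-dibromo-6-methoxyphenoxy)phenol F6. Br2 (2 equiv) in AcOH at 20 °C would then brominate para and ortho to the free OH to give 10.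

3. Step 1. Hydrolysis of bromoacetate to glycolate may outrun attack by the hindered, weakly nucleophilic phenoxide, so that conversion stalls. The fallback sets out from 1 and comes back at 3. A Mitsunobu reaction of the acidic phenol 1 with methyl glycolate (PPh3, DIAD, THF, 0 to 20 °C), which activates the alcohol carbon instead of relying on a haloacetate, would give methyl 2-(2,4-dibromo-6-methoxyphenoxy)acetate F7. Saponification (LiOH, THF/H2O, 20 °C; then HCl) would return acid 3.

Further compounds
F1 | step 3 | 2,4-dibromo-6-(2,4-dibromo-6-methoxyphenoxy)benzaldehyde | COc1cc(Br)cc(Br)c1Oc1cc(Br)cc(Br)c1C=O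
F2 | step 3 | 2,4-dibromo-6-(2,4-dibromo-6-methoxyphenoxy)phenyl formate | COc1cc(Br)cc(Br)c1Oc1cc(Br)cc(Br)c1OC=O
F3 | step 2 | 1,5-dibromo-3-methoxy-2-(2-nitrophenoxy)benzene | COc1cc(Br)cc(Br)c1Oc1ccccc1[N+](=O)[O-]
F4 | step 2 | 2-(2,4-dibromo-6-methoxyphenoxy)aniline | COc1cc(Br)cc(Br)c1Oc1ccccc1N
F5 | step 2 | 2-(2,4-dibromo-6-methoxyphenoxy)benzenediazonium hydrogen sulfate | COc1cc(Br)cc(Br)c1Oc1ccccc1[N+]#N.OS(=O)(=O)[O-]
F6 | step 2 | 2-(2,4-dibromo-6-methoxyphenoxy)phenol | COc1cc(Br)cc(Br)c1Oc1ccccc1O
F7 | step 1 | methyl 2-(2,4-dibromo-6-methoxyphenoxy)acetate | COC(=O)COc1c(Br)cc(Br)cc1OC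
A1 | direct plan | 2,4-dibromo-6-methoxyphenol | COc1cc(Br)cc(Br)c1O
A2 | direct plan | 2-chlorocyclohexanone (racemic) | O=C1CCCCC1Cl
A3 | direct plan | 2-(2,4-dibromo-6-methoxyphenoxy)cyclohexan-1-one (racemic) | COc1cc(Br)cc(Br)c1OC1CCCCC1=O
A4 | direct plan | 2-(2,4-dibromo-6-methoxyphenoxy)phenol | COc1cc(Br)cc(Br)c1Oc1ccccc1O
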